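## Retrosynthetic overview

1. The target 31 comes from global desilylation of 30. The C11–C12 bond of 30 is made by an electroreductive Cr/Ni alkenyl–aldehyde coupling of aldehyde 13 (C1–C11) with (E)-vinyl iodide 28 (C12–C23), with Felkin control at C11.
2. Vinyl iodide 28 comes from the ring B alcohol 23 by a stereoinvertive alkynylation at C14 (new reaction), then hydrozirconation–iodination. Ring B is built from pentan-3-one, (R)-lactate (C14) and a Fráter–Seebach ester (C20, C21).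
3. Aldehyde 13 comes from the ring A aldehyde 7 by (Z)-crotylboration (C9, C10), silylation and oxidative cleavage. Ring A is built from 4-methylheptane-3,5-dione and the (S)-Roche ester (C8).
4. Ring order: ring A (step 3) and ring B (step 13) are each closed by triketone cyclodehydration before the fragment union; no ring is formed after it.

Assumption: 1, 3, 8, 14, 16, 18 and 24 are bought; backbone atoms are numbered C1–C23 from the ethyl group on ring A (C3–C7 = ring A, C8–C14 = linker, C15–C19 = ring B, C20–C23 = right-hand chain), so the target is 8S,9S,10S,11R,12E,14R,20R,21R.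

## Route

Step 1
Reactants: 1 methyl (S)-3-hydroxy-2-methylpropanoate
Product: 2 methyl (S)-3-[(tert-butyldimethylsilyl)oxy]-2-methylpropanoate
Conditions: TBSCl, imidazole, CH2Cl2, 0 °C to rt
Reagents that add atoms: tert-butyldimethylsilyl chloride, CC(C)(C)[Si](C)(C)Cl
Why: Silyl ether formation masks the primary hydroxyl so that it cannot take part in the Claisen and ring-closing steps; the bought C8 centre is untouched.

Step 2
Reactants: 2 methyl (S)-3-[(tert-butyldimethylsilyl)oxy]-2-methylpropanoate; 3 4-methylheptane-3,5-dione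
Product: 4 (8S)-9-[(tert-butyldimethylsilyl)oxy]-4,6,8-trimethylnonane-3,5,7-trione (keto–enol and C4/C6 epimer mixture)
Conditions: 3 (2.5 equiv), LiN(i-Pr)2 (5.0 equiv), THF, −78 to 0 °C; then 2, −78 to −20 °C; aq. NH4Cl
Reagents that add atoms: none
Why: Hauser-type Claisen acylation, in which the terminal carbanion of the diketone dianion attacks the ester faster than it deprotonates it, so C8 is kept.

Step 3
Reactants: 4 (8S)-9-[(tert-butyldimethylsilyl)oxy]-4,6,8-trimethylnonane-3,5,7-trione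
Product: 6 2-ethyl-6-[(2S)-1-hydroxypropan-2-yl]-3,5-dimethyl-4H-pyran-4-one, via silyl ether pyranone 5 (not isolated)
Conditions: PPh3, CCl4, THF, rt; then MeOH, rt
Reagents that add atoms: none
Why: Appel-type cyclodehydration of the 1,3,5-triketone closes ring A without acid or base strong enough to enolise C8, and the HCl formed then cleaves the primary silyl ether by methanolysis.

Step 4
Reactants: 6 2-ethyl-6-[(2S)-1-hydroxypropan-2-yl]-3,5-dimethyl-4H-pyran-4-one
Product: 7 (2R)-2-(6-ethyl-3,5-dimethyl-4-oxo-4H-pyran-2-yl)propanal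
Conditions: Dess–Martin periodinane, NaHCO3, CH2Cl2, 0 °C; used at once
Reagents that add atoms: none
Why: Buffered Dess–Martin oxidation gives the aldehyde under neutral conditions, so the labile C8 centre next to the pyranone is not epimerised (the descriptor changes only by priority).

Step 5
Reactants: 7 (2R)-2-(6-ethyl-3,5-dimethyl-4-oxo-4H-pyran-2-yl)propanal; 8 2-[(2Z)-but-2-en-1-yl]-4,4,5,5-tetramethyl-1,3,2-dioxaborolane
Product: 10 2-ethyl-6-[(2S,3S,4R)-3-hydroxy-4-methylhex-5-en-2-yl]-3,5-dimethyl-4H-pyran-4-one, via pinacol borate ester 9 (not isolated)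
Conditions: 8 (1.5 equiv), 4 Å MS, toluene, −20 °C to rt; aq. NaHCO3
Reagents that add atoms: none
Why: Crotylboration through a chair Zimmerman–Traxler transition state, where the (Z)-crotyl group gives the 9,10-syn pair and avoidance of syn-pentane strain between its Z-methyl and the C8 methyl enforces anti-Felkin attack (8,9-anti), so C9 and C10 are both set by C8.

Step 6
Reactants: 10 2-ethyl-6-[(2S,3S,4R)-3-hydroxy-4-methylhex-5-en-2-yl]-3,5-dimethyl-4H-pyran-4-one
Product: 11 2-ethyl-3,5-dimethyl-6-[(2S,3S,4R)-4-methyl-3-[(triethylsilyl)oxy]hex-5-en-2-yl]-4H-pyran-4-one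
Conditions: TESCl, imidazole, DMF, 0 °C to rt
Reagents that add atoms: chlorotriethylsilane, CC[Si](CC)(CC)Cl
Why: Silyl ether formation with a chloride (no silyl triflate, which would activate the pyranone) gives a non-chelating C9 ether needed for Felkin control in step 16.

Step 7
Reactants: 11 2-ethyl-3,5-dimethyl-6-[(2S,3S,4R)-4-methyl-3-[(triethylsilyl)oxy]hex-5-en-2-yl]-4H-pyran-4-one
Product: 13 (2S,3R,4S)-4-(6-ethyl-3,5-dimethyl-4-oxo-4H-pyran-2-yl)-2-methyl-3-[(triethylsilyl)oxy]pentanal, via vicinal diol 12 (not isolated)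
Conditions: OsO4 (2 mol%), NaIO4, 2,6-lutidine, dioxane–H2O 3:1, rt
Reagents that add atoms: sodium periodate, [Na+].[O-]I(=O)(=O)=O
Why: Lemieux–Johnson oxidative cleavage, in which the terminal alkene is dihydroxylated far faster than the tetrasubstituted, electron-poor pyranone double bonds, and C10 is not epimerised in the buffered medium.

Step 8
Reactants: 14 methyl (2R)-2-hydroxypropanoate
Product: 15 methyl (2R)-2-[(triethylsilyl)oxy]propanoate
Conditions: TESCl, imidazole, CH2Cl2, 0 °C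
Reagents that add atoms: chlorotriethylsilane, CC[Si](CC)(CC)Cl
Why: Silyl ether formation protects the lactate hydroxyl (future C14–O) with a group that can later be removed in the presence of a tert-butyldimethylsilyl ether.

Step 9
Reactants: 15 methyl (2R)-2-[(triethylsilyl)oxy]propanoate; 16 pentan-3-one
Product: 17 (2R)-4-methyl-2-[(triethylsilyl)oxy]heptane-3,5-dione (keto–enol and C4 epimer mixture)
Conditions: 16 (2.2 equiv), LiN(i-Pr)2 (2.2 equiv), THF, −78 °C; then 15, −78 to 0 °C; aq. NH4Cl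
Reagents that add atoms: none
Why: Crossed Claisen acylation of the ketone enolate by the reactive α-silyloxy ester, whose product sits as its diketonate so the lactate centre is not deprotonated.

Step 10
Reactants: 18 methyl (3R)-3-hydroxypentanoate
Product: 19 methyl (2R,3R)-3-hydroxy-2-methylpentanoate
Conditions: LiN(i-Pr)2 (2.2 equiv), THF, −78 to −20 °C; MeI, DMPU, −78 to 0 °C; aq. NH4Cl
Reagents that add atoms: iodomethane, CI
Why: Fráter–Seebach alkylation, in which the chelated alkoxide–enolate dianion is methylated on the face away from the ethyl group to give the anti (2R,3R) ester, so C20 is set by the bought C21 centre.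

Step 11
Reactants: 19 methyl (2R,3R)-3-hydroxy-2-methylpentanoate
Product: 20 methyl (2R,3R)-3-[(tert-butyldimethylsilyl)oxy]-2-methylpentanoate
Conditions: TBSOTf, 2,6-lutidine, CH2Cl2, −78 to 0 °C
Reagents that add atoms: tert-butyldimethylsilyl triflate, CC(C)(C)[Si](C)(C)OS(=O)(=O)C(F)(F)F
Why: Silyl ether formation blocks the C21 hydroxyl, which would otherwise close a dihydropyranone in step 13.

Step 12
Reactants: 17 (2R)-4-methyl-2-[(triethylsilyl)oxy]heptane-3,5-dione; 20 methyl (2R,3R)-3-[(tert-butyldimethylsilyl)oxy]-2-methylpentanoate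
Product: 21 (2R,8R,9R)-9-[(tert-butyldimethylsilyl)oxy]-4,6,8-trimethyl-2-[(triethylsilyl)oxy]undecane-3,5,7-trione (keto–enol and C4/C6 epimer mixture)
Conditions: 17 (2.2 equiv), LiN(i-Pr)2 (4.4 equiv), THF, −78 to 0 °C; then 20, −78 to −10 °C; aq. NH4Cl
Reagents that add atoms: none
Why: Hauser dianion Claisen acylation, in which the second deprotonation occurs at the ethyl CH2 and not at the hindered α-silyloxy methine (as for lactate-derived ethyl ketones), so the three stereocentres are carried through.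

Step 13
Reactants: 21 (2R,8R,9R)-9-[(tert-butyldimethylsilyl)oxy]-4,6,8-trimethyl-2-[(triethylsilyl)oxy]undecane-3,5,7-trione
Product: 23 2-[(2R,3R)-3-[(tert-butyldimethylsilyl)oxy]pentan-2-yl]-6-[(1R)-1-hydroxyethyl]-3,5-dimethyl-4H-pyran-4-one, via triethylsilyl ether pyranone 22 (not isolated)
Conditions: PPh3, CCl4, THF, rt; then MeOH, 0 °C
Reagents that add atoms: none
Why: Appel-type cyclodehydration closes ring B while both hydroxyls are still silylated (no furanone or dihydropyranone), and the HCl formed then removes the triethylsilyl group selectively by methanolysis while the hindered secondary tert-butyldimethylsilyl ether survives.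

Step 14
Reactants: 23 2-[(2R,3R)-3-[(tert-butyldimethylsilyl)oxy]pentan-2-yl]-6-[(1R)-1-hydroxyethyl]-3,5-dimethyl-4H-pyran-4-one; 24 prop-1-ynyllithium
Product: 26 2-[(2R,3R)-3-[(tert-butyldimethylsilyl)oxy]pentan-2-yl]-3,5-dimethyl-6-[(2R)-pent-3-yn-2-yl]-4H-pyran-4-one, via lateral triflate 25 (not isolated)
Conditions: Tf2O, 2,6-di-tert-butyl-4-methylpyridine, CH2Cl2, −78 °C; then Li[AlMe3(C≡CMe)] (3 equiv, from 24 and AlMe3), toluene, −78 to −30 °C
Reagents that add atoms: triflic anhydride, O=S(=O)(OS(=O)(=O)C(F)(F)F)C(F)(F)F (its atoms stay only in 25)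
Why: Proposed new method: stereoinvertive sp–sp3 substitution at the lateral carbon of a 4-pyranone, in which triflate 25 behaves as a vinylogous α-triflyloxy ketone (ionisation is disfavoured by the electron-poor ring, backside attack is accelerated by overlap with the ring π* system), so the weakly basic alkynyl aluminate transfers its propynyl group by SN2 with inversion and turns the bought (R)-lactate centre into C14 (R) and forms the C13–C14 bond without touching C20; the closest known reactions are the invertive displacement of lactate-type α-triflyloxy esters by organozincates and cuprates and alkynyl transfer from alkynylalanates to epoxides.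

Step 15
Reactants: 26 2-[(2R,3R)-3-[(tert-butyldimethylsilyl)oxy]pentan-2-yl]-3,5-dimethyl-6-[(2R)-pent-3-yn-2-yl]-4H-pyran-4-one
Product: 28 2-[(2R,3R)-3-[(tert-butyldimethylsilyl)oxy]pentan-2-yl]-6-[(2R,3E)-4-iodopent-3-en-2-yl]-3,5-dimethyl-4H-pyran-4-one, via alkenylzirconocene chloride 27 (not isolated)
Conditions: Cp2Zr(H)Cl (2.5 equiv), THF, 50 °C; then I2, 0 °C
Reagents that add atoms: Cp2Zr(H)Cl, [H][Zr](Cl)(C1C=CC=C1)C1C=CC=C1 (its heavy atoms stay only in 27); iodine, II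
Why: Hydrozirconation–iodination, in which syn addition under thermodynamic control places zirconium on the methyl-bearing alkyne carbon away from the branched C14, and iodinolysis with retention gives the (E)-2-iodoalkene.

Step 16
Reactants: 13 (2S,3R,4S)-4-(6-ethyl-3,5-dimethyl-4-oxo-4H-pyran-2-yl)-2-methyl-3-[(triethylsilyl)oxy]pentanal; 28 2-[(2R,3R)-3-[(tert-butyldimethylsilyl)oxy]pentan-2-yl]-6-[(2R,3E)-4-iodopent-3-en-2-yl]-3,5-dimethyl-4H-pyran-4-one
Product: 30 C9-O-triethylsilyl C21-O-tert-butyldimethylsilyl ether of 31 (free C11 hydroxyl; 8S,9S,10R,11R,12E,14R,20R,21R, the C10 descriptor differing from 31 only through priority), via zirconocene alkoxide 29 (not isolated)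
Conditions: CrCl3 (20 mol%), NiCl2(dme) (2 mol%), Cp2ZrCl2 (1.1 equiv), Et4NClO4, DMF, Al anode, Ni-foam cathode, constant current (2.5 F per mol), rt; aq. citric acid
Reagents that add atoms: zirconocene dichloride, Cl[Zr](Cl)(C1C=CC=C1)C1C=CC=C1 (its atoms stay only in 29)
Why: Electrochemical Nozaki–Hiyama–Kishi coupling, in which cathodic reduction keeps chromium in its divalent state, nickel mediates formation of the alkenylchromium with retention of the E geometry, and this adds to the α-methyl aldehyde in the Felkin sense (anti to the C9 branch, non-chelating silyl ether) to form C11–C12 and set C11 (10,11-syn, 11R).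

Step 17
Reactants: 30 C9-O-triethylsilyl C21-O-tert-butyldimethylsilyl ether of 31
Product: 31 2-ethyl-6-[(2S,3S,4S,5R,6E,8R)-3,5-dihydroxy-8-{6-[(2R,3R)-3-hydroxypentan-2-yl]-3,5-dimethyl-4-oxo-4H-pyran-2-yl}-4,6-dimethylnon-6-en-2-yl]-3,5-dimethyl-4H-pyran-4-one
Conditions: HF·pyridine, pyridine, THF, 0 °C to rt
Reagents that add atoms: none
Why: Fluoride-mediated desilylation removes both silyl ethers under buffered, non-basic conditions that leave the pyranones, the allylic alcohol and all eight stereo-elements untouched.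

## Compound list

1 | methyl (S)-3-hydroxy-2-methylpropanoate | COC(=O)[C@@H](C)CO | starting material
2 | methyl (S)-3-[(tert-butyldimethylsilyl)oxy]-2-methylpropanoate | COC(=O)[C@@H](C)CO[Si](C)(C)C(C)(C)C | intermediate
3 | 4-methylheptane-3,5-dione | CCC(=O)C(C)C(=O)CC | starting material
4 | (8S)-9-[(tert-butyldimethylsilyl)oxy]-4,6,8-trimethylnonane-3,5,7-trione | CCC(=O)C(C)C(=O)C(C)C(=O)[C@@H](C)CO[Si](C)(C)C(C)(C)C | intermediate
5 | 2-[(2S)-1-[(tert-butyldimethylsilyl)oxy]propan-2-yl]-6-ethyl-3,5-dimethyl-4H-pyran-4-one | CCc1oc([C@@H](C)CO[Si](C)(C)C(C)(C)C)c(C)c(=O)c1C | intermediate (not isolated)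
6 | 2-ethyl-6-[(2S)-1-hydroxypropan-2-yl]-3,5-dimethyl-4H-pyran-4-one | CCc1oc([C@@H](C)CO)c(C)c(=O)c1C | intermediate
7 | (2R)-2-(6-ethyl-3,5-dimethyl-4-oxo-4H-pyran-2-yl)propanal | CCc1oc([C@@H](C)C=O)c(C)c(=O)c1C | intermediate
8 | 2-[(2Z)-but-2-en-1-yl]-4,4,5,5-tetramethyl-1,3,2-dioxaborolane | C/C=C\CB1OC(C)(C)C(C)(C)O1 | starting material
9 | O-(4,4,5,5-tetramethyl-1,3,2-dioxaborolan-2-yl) ether of 10 | CCc1oc([C@@H](C)[C@@H](OB2OC(C)(C)C(C)(C)O2)[C@H](C)C=C)c(C)c(=O)c1C | intermediate (not isolated)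
10 | 2-ethyl-6-[(2S,3S,4R)-3-hydroxy-4-methylhex-5-en-2-yl]-3,5-dimethyl-4H-pyran-4-one | CCc1oc([C@@H](C)[C@@H](O)[C@H](C)C=C)c(C)c(=O)c1C | intermediate
11 | 2-ethyl-3,5-dimethyl-6-[(2S,3S,4R)-4-methyl-3-[(triethylsilyl)oxy]hex-5-en-2-yl]-4H-pyran-4-one | CCc1oc([C@@H](C)[C@@H](O[Si](CC)(CC)CC)[C@H](C)C=C)c(C)c(=O)c1C | intermediate
12 | 5,6-diol of 11 (both C5 epimers of the side chain) | CCc1oc([C@@H](C)[C@@H](O[Si](CC)(CC)CC)[C@H](C)C(O)CO)c(C)c(=O)c1C | intermediate (not isolated)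
13 | (2S,3R,4S)-4-(6-ethyl-3,5-dimethyl-4-oxo-4H-pyran-2-yl)-2-methyl-3-[(triethylsilyl)oxy]pentanal | CCc1oc([C@@H](C)[C@@H](O[Si](CC)(CC)CC)[C@H](C)C=O)c(C)c(=O)c1C | intermediate
14 | methyl (2R)-2-hydroxypropanoate | C[C@@H](O)C(=O)OC | starting material
15 | methyl (2R)-2-[(triethylsilyl)oxy]propanoate | C[C@@H](O[Si](CC)(CC)CC)C(=O)OC | intermediate
16 | pentan-3-one | CCC(=O)CC | starting material
17 | (2R)-4-methyl-2-[(triethylsilyl)oxy]heptane-3,5-dione | CCC(=O)C(C)C(=O)[C@@H](C)O[Si](CC)(CC)CC | intermediate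
18 | methyl (3R)-3-hydroxypentanoate | CC[C@@H](O)CC(=O)OC | starting material
19 | methyl (2R,3R)-3-hydroxy-2-methylpentanoate | COC(=O)[C@H](C)[C@H](O)CC | intermediate
20 | methyl (2R,3R)-3-[(tert-butyldimethylsilyl)oxy]-2-methylpentanoate | COC(=O)[C@H](C)[C@H](O[Si](C)(C)C(C)(C)C)CC | intermediate
21 | (2R,8R,9R)-9-[(tert-butyldimethylsilyl)oxy]-4,6,8-trimethyl-2-[(triethylsilyl)oxy]undecane-3,5,7-trione | O=C([C@H](C)[C@H](O[Si](C)(C)C(C)(C)C)CC)C(C)C(=O)C(C)C(=O)[C@@H](C)O[Si](CC)(CC)CC | intermediate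
22 | 2-[(2R,3R)-3-[(tert-butyldimethylsilyl)oxy]pentan-2-yl]-3,5-dimethyl-6-[(1R)-1-[(triethylsilyl)oxy]ethyl]-4H-pyran-4-one | C[C@@H](O[Si](CC)(CC)CC)c1oc([C@H](C)[C@H](O[Si](C)(C)C(C)(C)C)CC)c(C)c(=O)c1C | intermediate (not isolated)
23 | 2-[(2R,3R)-3-[(tert-butyldimethylsilyl)oxy]pentan-2-yl]-6-[(1R)-1-hydroxyethyl]-3,5-dimethyl-4H-pyran-4-one | C[C@@H](O)c1oc([C@H](C)[C@H](O[Si](C)(C)C(C)(C)C)CC)c(C)c(=O)c1C | intermediate
24 | prop-1-ynyllithium | CC#C[Li] | starting material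
25 | (1R)-1-{6-[(2R,3R)-3-[(tert-butyldimethylsilyl)oxy]pentan-2-yl]-3,5-dimethyl-4-oxo-4H-pyran-2-yl}ethyl trifluoromethanesulfonate | C[C@@H](OS(=O)(=O)C(F)(F)F)c1oc([C@H](C)[C@H](O[Si](C)(C)C(C)(C)C)CC)c(C)c(=O)c1C | intermediate (not isolated)
26 | 2-[(2R,3R)-3-[(tert-butyldimethylsilyl)oxy]pentan-2-yl]-3,5-dimethyl-6-[(2R)-pent-3-yn-2-yl]-4H-pyran-4-one | CC#C[C@@H](C)c1oc([C@H](C)[C@H](O[Si](C)(C)C(C)(C)C)CC)c(C)c(=O)c1C | intermediate
27 | chlorobis(cyclopentadienyl)zirconium (E)-alkenyl derivative of 26 (Zr on C12, trans to C14) | Cl[Zr](C1C=CC=C1)(C1C=CC=C1)/C(C)=C/[C@@H](C)c1oc([C@H](C)[C@H](O[Si](C)(C)C(C)(C)C)CC)c(C)c(=O)c1C | intermediate (not isolated)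
28 | 2-[(2R,3R)-3-[(tert-butyldimethylsilyl)oxy]pentan-2-yl]-6-[(2R,3E)-4-iodopent-3-en-2-yl]-3,5-dimethyl-4H-pyran-4-one | I/C(C)=C/[C@@H](C)c1oc([C@H](C)[C@H](O[Si](C)(C)C(C)(C)C)CC)c(C)c(=O)c1C | intermediate
29 | C11-O-[chlorobis(cyclopentadienyl)zirconium] alkoxide of 30 | CCc1oc([C@@H](C)[C@@H](O[Si](CC)(CC)CC)[C@H](C)[C@@H](O[Zr](Cl)(C3C=CC=C3)C3C=CC=C3)/C(C)=C/[C@@H](C)c2oc([C@H](C)[C@H](O[Si](C)(C)C(C)(C)C)CC)c(C)c(=O)c2C)c(C)c(=O)c1C | intermediate (not isolated)
30 | C9-O-triethylsilyl C21-O-tert-butyldimethylsilyl ether of 31 (C11–OH free) | CCc1oc([C@@H](C)[C@@H](O[Si](CC)(CC)CC)[C@H](C)[C@@H](O)/C(C)=C/[C@@H](C)c2oc([C@H](C)[C@H](O[Si](C)(C)C(C)(C)C)CC)c(C)c(=O)c2C)c(C)c(=O)c1C | intermediate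
31 | 2-ethyl-6-[(2S,3S,4S,5R,6E,8R)-3,5-dihydroxy-8-{6-[(2R,3R)-3-hydroxypentan-2-yl]-3,5-dimethyl-4-oxo-4H-pyran-2-yl}-4,6-dimethylnon-6-en-2-yl]-3,5-dimethyl-4H-pyran-4-one | CCc1oc([C@@H](C)[C@@H](O)[C@H](C)[C@@H](O)/C(C)=C/[C@@H](C)c2oc([C@H](C)[C@H](O)CC)c(C)c(=O)c2C)c(C)c(=O)c1C | target

## Step count and risks

Total steps: 17. Longest linear sequence: 9 (steps 1–7, 16, 17).

**Step 14 (the proposed alkynylation).** The triflate may eliminate to the 2-vinylpyranone, or ionise and racemise C14. The fallback uses only known chemistry, sets out from 16 and 20, and rejoins the route at 31.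
- Pentan-3-one 16 is acylated (LiN(i-Pr)2, THF) with methyl (R)-3-[(tert-butyldimethylsilyl)oxy]-2-methylpropanoate F1, itself made from bought methyl (R)-3-hydroxy-2-methylpropanoate with TBSCl as in step 1, to give (2R)-1-[(tert-butyldimethylsilyl)oxy]-2,4-dimethylheptane-3,5-dione F2.
- The dianion of F2 is acylated with 20 as in step 12 to give (2R,8R,9R)-1,9-bis[(tert-butyldimethylsilyl)oxy]-2,4,6,8-tetramethylundecane-3,5,7-trione F3.
- PPh3/CCl4 closes ring B to 2-[(2R,3R)-3-[(tert-butyldimethylsilyl)oxy]pentan-2-yl]-6-[(2R)-1-[(tert-butyldimethylsilyl)oxy]propan-2-yl]-3,5-dimethyl-4H-pyran-4-one F4, and camphorsulfonic acid in MeOH at 0 °C frees only the primary hydroxyl to give 2-[(2R,3R)-3-[(tert-butyldimethylsilyl)oxy]pentan-2-yl]-6-[(2R)-1-hydroxypropan-2-yl]-3,5-dimethyl-4H-pyran-4-one F5.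
- Dess–Martin oxidation gives (2S)-2-{6-[(2R,3R)-3-[(tert-butyldimethylsilyl)oxy]pentan-2-yl]-3,5-dimethyl-4-oxo-4H-pyran-2-yl}propanal F6.
- Wittig reaction with 2-(triphenylphosphoranylidene)pentan-3-one gives 2-[(2R,3R)-3-[(tert-butyldimethylsilyl)oxy]pentan-2-yl]-3,5-dimethyl-6-[(2R,3E)-4-methyl-5-oxohept-3-en-2-yl]-4H-pyran-4-one F7.
- The (Z)-boron enolate of F7 (Bu2BOTf, i-Pr2NEt, −78 °C) adds to aldehyde 7 in a syn, anti-Felkin aldol to give the C21-O-tert-butyldimethylsilyl ether of 11-oxo-31 F8.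
- Et2BOMe/NaBH4 reduction directed by the C9 hydroxyl gives the C21-O-tert-butyldimethylsilyl ether of 31 F9, and HF·pyridine as in step 17 gives 31.

**Step 16 (electrochemical coupling).** Felkin selectivity at C11 with a β-silyloxy α-methyl aldehyde may be only moderate. The fallback sets out from 30 (as its C11 epimer mixture), sets C11 by directed reduction instead of during the coupling, and rejoins at 31.
- Dess–Martin oxidation gives the C9-O-triethylsilyl C21-O-tert-butyldimethylsilyl ether of 11-oxo-31 F10.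
- HF·pyridine gives 11-oxo-31 (the 9,21-dihydroxy C11 enone) F11.
- Et2BOMe/NaBH4 at −78 °C, directed by the C9 hydroxyl, gives the 9,11-syn diol 31.

**Step 5 (crotylboration of the labile aldehyde).** Aldehyde 7 may epimerise at C8 during the slow addition, or the facial selectivity may be low. The fallback sets out from 7, replaces the allylation and oxidative cleavage by an aldol, and rejoins at 13.
- Aldehyde 7 is treated at −78 °C with the (Z)-boron enolate of S-phenyl propanethioate (Bu2BOTf, i-Pr2NEt), which reacts quickly and gives the syn, anti-Felkin aldol S-phenyl (2S,3R,4S)-4-(6-ethyl-3,5-dimethyl-4-oxo-4H-pyran-2-yl)-3-hydroxy-2-methylpentanethioate F12.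
- TESCl/imidazole gives S-phenyl (2S,3R,4S)-4-(6-ethyl-3,5-dimethyl-4-oxo-4H-pyran-2-yl)-2-methyl-3-[(triethylsilyl)oxy]pentanethioate F13.
- Fukuyama reduction (Et3SiH, Pd/C, acetone) gives 13.

## Further compounds

F1 | step 14 | methyl (R)-3-[(tert-butyldimethylsilyl)oxy]-2-methylpropanoate | COC(=O)[C@H](C)CO[Si](C)(C)C(C)(C)C
F2 | step 14 | (2R)-1-[(tert-butyldimethylsilyl)oxy]-2,4-dimethylheptane-3,5-dione | CCC(=O)C(C)C(=O)[C@H](C)CO[Si](C)(C)C(C)(C)C
F3 | step 14 | (2R,8R,9R)-1,9-bis[(tert-butyldimethylsilyl)oxy]-2,4,6,8-tetramethylundecane-3,5,7-trione | O=C([C@H](C)[C@H](O[Si](C)(C)C(C)(C)C)CC)C(C)C(=O)C(C)C(=O)[C@H](C)CO[Si](C)(C)C(C)(C)C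
F4 | step 14 | 2-[(2R,3R)-3-[(tert-butyldimethylsilyl)oxy]pentan-2-yl]-6-[(2R)-1-[(tert-butyldimethylsilyl)oxy]propan-2-yl]-3,5-dimethyl-4H-pyran-4-one | CC(C)(C)[Si](C)(C)OC[C@@H](C)c1oc([C@H](C)[C@H](O[Si](C)(C)C(C)(C)C)CC)c(C)c(=O)c1C
F5 | step 14 | 2-[(2R,3R)-3-[(tert-butyldimethylsilyl)oxy]pentan-2-yl]-6-[(2R)-1-hydroxypropan-2-yl]-3,5-dimethyl-4H-pyran-4-one | OC[C@@H](C)c1oc([C@H](C)[C@H](O[Si](C)(C)C(C)(C)C)CC)c(C)c(=O)c1C
F6 | step 14 | (2S)-2-{6-[(2R,3R)-3-[(tert-butyldimethylsilyl)oxy]pentan-2-yl]-3,5-dimethyl-4-oxo-4H-pyran-2-yl}propanal | O=C[C@@H](C)c1oc([C@H](C)[C@H](O[Si](C)(C)C(C)(C)C)CC)c(C)c(=O)c1C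
F7 | step 14 | 2-[(2R,3R)-3-[(tert-butyldimethylsilyl)oxy]pentan-2-yl]-3,5-dimethyl-6-[(2R,3E)-4-methyl-5-oxohept-3-en-2-yl]-4H-pyran-4-one | CCC(=O)/C(C)=C/[C@@H](C)c1oc([C@H](C)[C@H](O[Si](C)(C)C(C)(C)C)CC)c(C)c(=O)c1C
F8 | step 14 | C21-O-tert-butyldimethylsilyl ether of 11-oxo-31 | CCc1oc([C@@H](C)[C@@H](O)[C@H](C)C(=O)/C(C)=C/[C@@H](C)c2oc([C@H](C)[C@H](O[Si](C)(C)C(C)(C)C)CC)c(C)c(=O)c2C)c(C)c(=O)c1C
F9 | step 14 | C21-O-tert-butyldimethylsilyl ether of 31 | CCc1oc([C@@H](C)[C@@H](O)[C@H](C)[C@@H](O)/C(C)=C/[C@@H](C)c2oc([C@H](C)[C@H](O[Si](C)(C)C(C)(C)C)CC)c(C)c(=O)c2C)c(C)c(=O)c1C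
F10 | step 16 | C9-O-triethylsilyl C21-O-tert-butyldimethylsilyl ether of 11-oxo-31 | CCc1oc([C@@H](C)[C@@H](O[Si](CC)(CC)CC)[C@H](C)C(=O)/C(C)=C/[C@@H](C)c2oc([C@H](C)[C@H](O[Si](C)(C)C(C)(C)C)CC)c(C)c(=O)c2C)c(C)c(=O)c1C
F11 | step 16 | 11-oxo-31 (9,21-dihydroxy C11 enone) | CCc1oc([C@@H](C)[C@@H](O)[C@H](C)C(=O)/C(C)=C/[C@@H](C)c2oc([C@H](C)[C@H](O)CC)c(C)c(=O)c2C)c(C)c(=O)c1C
F12 | step 5 | S-phenyl (2S,3R,4S)-4-(6-ethyl-3,5-dimethyl-4-oxo-4H-pyran-2-yl)-3-hydroxy-2-methylpentanethioate | CCc1oc([C@@H](C)[C@@H](O)[C@H](C)C(=O)Sc2ccccc2)c(C)c(=O)c1C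
F13 | step 5 | S-phenyl (2S,3R,4S)-4-(6-ethyl-3,5-dimethyl-4-oxo-4H-pyran-2-yl)-2-methyl-3-[(triethylsilyl)oxy]pentanethioate | CCc1oc([C@@H](C)[C@@H](O[Si](CC)(CC)CC)[C@H](C)C(=O)Sc2ccccc2)c(C)c(=O)c1C
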